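A direct plan would start from kaempferol A1, acetylate all four hydroxyls (tetraacetate A2), exchange the 7-acetate for a prenyl ether (triacetate A3) and, once the other acetates are removed, force a [3,3] shift of the prenyl group from O7 to C8.
Its weakest steps would be: (a) the O7-selective etherification, which would rest on a lability ranking among four aryl acetates and would spend protecting-group operations without adding complexity; (b) the aromatic Claisen rearrangement, which would have to choose C8 over C6 under forcing conditions in which the new ortho-hydroxyaryl allyl unit can cyclise, rearrange abnormally or migrate on to C6; (c) the handling of a free, air-sensitive polyphenolate through that step.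

The route would build ring A around the quaternary substituent instead of alkylating a finished ring. It exploits that C8 lies between two oxygen-bearing carbons of ring A: C7 and C8 arrive as the sp carbons of a siloxyalkyne that already carries the 2-methylbut-3-en-2-yl group, and C8a (as a ketene carbonyl), C6, C5 and C4a come from 3-ethoxycyclobutenone. One thermal cascade would form C8–C8a and C6–C7, close the benzene ring and tell the three oxygens apart (O1 free, O5 ethyl, O7 silyl). No O-prenylation or sigmatropic shift is needed, and ring C can close only onto the free oxygen next to C8, so no 6-isomer can arise.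

Key step: step 2

Remark: 1, 7 and 16 are taken as catalogue compounds; every stereocentre created on the way (in 9 and 19) is racemic and is erased before the achiral target.

Step 1
Reactants: 1 methyl 2,2-dimethylbut-3-enoate; 2 dibromomethane; 3 triisopropylsilyl chloride
Product: 6 triisopropyl[(3,3-dimethylpent-4-en-1-yn-1-yl)oxy]silane, via lithium dibromoenolate 4 (not isolated), via lithium ynolate 5 (not isolated)
Conditions: CH2Br2, lithium 2,2,6,6-tetramethylpiperidide, THF, −78 °C; then n-BuLi, −78 → 0 °C; then i-Pr3SiCl, −78 → 23 °C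
Reagents that add atoms: dibromomethane (2), BrCBr; triisopropylsilyl chloride (3), CC(C)[Si](Cl)(C(C)C)C(C)C
Why: Kowalski-type ester-to-ynolate homologation, in which acylation of LiCHBr2 gives the dibromoketone enolate 4, bromine–lithium exchange triggers the carbenoid 1,2-shift of the tertiary group to ynolate 5, and the bulky silyl chloride traps 5 on oxygen; the alkene has no allylic hydrogen and is inert to the bases, and no stereocentre is formed.

Step 2
Reactants: 6 triisopropyl[(3,3-dimethylpent-4-en-1-yn-1-yl)oxy]silane; 7 3-ethoxycyclobut-2-en-1-one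
Product: 12 5-ethoxy-2-(2-methylbut-3-en-2-yl)-3-(triisopropylsilyloxy)phenol, via vinylketene 8 (not isolated), via 4-vinylcyclobutenone 9 (not isolated), via dienylketene 10 (not isolated), via cyclohexadienone 11 (not isolated)
Conditions: 6 (1.2 equiv), 7 (1.0 equiv), toluene (0.5 M), Ar, 80 °C, 8 h, then 110 °C, 3 h
Reagents that add atoms: 3-ethoxycyclobut-2-en-1-one (7), CCOC1=CC(=O)C1
Why: In this Danheiser benzannulation, 4π-electrocyclic opening of 7 gives vinylketene 8, whose carbonyl carbon bonds to the nucleophilic β-carbon of the ynol ether in a regiospecific [2+2] to give 9, and a second 4π opening to dienylketene 10, 6π-electrocyclisation to 11 and enolisation give phenol 12. The closest known reaction type is the thermal benzannulation of cyclobutenones with siloxyalkynes, which gives resorcinol monosilyl ethers with the alkyne substituent between the two oxygens. Ring A is closed by a thermal disrotatory 6π-electrocyclisation (C4a–C8a bond) after the cycloaddition has formed C8–C8a and C6–C7. No stereocentre survives, since the ring sp3 carbon of 9 is racemic and vanishes before aromatisation. The step needs regiocontrol of the ketene–alkyne union and chemoselectivity over the terminal alkene: the oxygen donor polarises the alkyne so that only the carbon bearing the tertiary group attacks the ketene carbonyl, which places that group between the new hydroxyl and the siloxy group, and a ketene adds to an ynol ether far faster than to an unactivated monosubstituted alkene. The steric demand of the tertiary group falls on an sp carbon that meets the unhindered sp carbon of the ketene, which is why 80–110 °C should suffice.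

Step 3
Reactants: 12 5-ethoxy-2-(2-methylbut-3-en-2-yl)-3-(triisopropylsilyloxy)phenol; 13 paraformaldehyde
Product: 15 6-ethoxy-2-hydroxy-3-(2-methylbut-3-en-2-yl)-4-(triisopropylsilyloxy)benzaldehyde, via salicyl alcohol 14 (not isolated)
Conditions: MgCl2 (2 equiv), Et3N (4 equiv), (CH2O)n (6 equiv), MeCN, 75 °C, 6 h; cold aq. citric acid work-up
Reagents that add atoms: paraformaldehyde (13), C=O
Why: In this Casnati–Skattebøl ortho-formylation the magnesium phenoxide delivers formaldehyde inside a chelate to the only free ortho carbon (the other bears the quaternary group), and alkoxide 14 passes hydride to a second formaldehyde (Oppenauer type); the para carbon is not touched, the non-acidic medium spares the silyl ether and the ortho-phenol/alkene pair, and no stereocentre is formed.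

Step 4
Reactants: 16 4-ethynylphenol; 3 triisopropylsilyl chloride
Product: 17 (4-ethynylphenoxy)triisopropylsilane
Conditions: i-Pr3SiCl (1.1 equiv), imidazole (2 equiv), DMF, 23 °C
Reagents that add atoms: triisopropylsilyl chloride (3), CC(C)[Si](Cl)(C(C)C)C(C)C
Why: Standard imidazole-mediated O-silylation of a phenol, which gives a silyl ether that withstands the organolithium, oxidation and amine steps ahead and leaves with the O7 silyl group in one fluoride treatment; no stereocentre is formed.

Step 5
Reactants: 15 6-ethoxy-2-hydroxy-3-(2-methylbut-3-en-2-yl)-4-(triisopropylsilyloxy)benzaldehyde; 17 (4-ethynylphenoxy)triisopropylsilane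
Product: 19 1-[6-ethoxy-2-hydroxy-3-(2-methylbut-3-en-2-yl)-4-(triisopropylsilyloxy)phenyl]-3-[4-(triisopropylsilyloxy)phenyl]prop-2-yn-1-ol (racemic), via lithium acetylide 18 (not isolated)
Conditions: 17 (2.6 equiv), n-BuLi (2.5 equiv), THF, −78 °C; then 15, −78 → 0 °C; aq. NH4Cl, crude product used at once
Reagents that add atoms: (4-ethynylphenoxy)triisopropylsilane (17), C#Cc1ccc(O[Si](C(C)C)(C(C)C)C(C)C)cc1
Why: 1,2-Addition of a lithium acetylide to an aldehyde, in which the first equivalent only deprotonates the phenol and the excess adds to the phenoxide aldehyde on warming; the carbinol centre is formed without control (racemic) and is oxidised away in step 6.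

Step 6
Reactants: 19 1-[6-ethoxy-2-hydroxy-3-(2-methylbut-3-en-2-yl)-4-(triisopropylsilyloxy)phenyl]-3-[4-(triisopropylsilyloxy)phenyl]prop-2-yn-1-ol
Product: 22 5-ethoxy-8-(2-methylbut-3-en-2-yl)-7-(triisopropylsilyloxy)-2-[4-(triisopropylsilyloxy)phenyl]-4H-chromen-4-one, via ynone 20 (not isolated), via enaminone 21 (not isolated)
Conditions: MnO2 (15 equiv), CH2Cl2, 23 °C; filter; then Et2NH (5 equiv), THF, 50 °C
Reagents that add atoms: none
Why: MnO2 oxidises the benzylic and propargylic alcohol to ynone 20, diethylamine adds to give enaminone 21, and the only free hydroxyl (next to the quaternary group, O5 being ethylated) displaces the amine by 6-endo addition–elimination, so neither the 5-exo aurone nor a 6-substituted isomer can form; this is the known flavone synthesis from ortho-hydroxyaryl ynones, and no stereocentre is formed.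

Step 7
Reactants: 22 5-ethoxy-8-(2-methylbut-3-en-2-yl)-7-(triisopropylsilyloxy)-2-[4-(triisopropylsilyloxy)phenyl]-4H-chromen-4-one; 23 hydrogen peroxide
Product: 26 5-ethoxy-3-hydroxy-8-(2-methylbut-3-en-2-yl)-7-(triisopropylsilyloxy)-2-[4-(triisopropylsilyloxy)phenyl]-4H-chromen-4-one, via 3-lithioflavone 24 (not isolated), via 3-boronate 25 (not isolated)
Conditions: lithium diisopropylamide (1.5 equiv), THF, −78 °C; B(OMe)3 (3 equiv), −78 → 0 °C; then AcOH, 30% H2O2, 0 → 23 °C
Reagents that add atoms: hydrogen peroxide (23), OO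
Why: Lithiation of the flavone at C3 (the vinylic hydrogen next to the carbonyl is the most acidic site), borylation and oxidation of the carbon–boron bond, a known way from flavones to flavonols; the silyl ethers, the ethyl ether and the alkene tolerate the hindered amide base and the buffered peroxide, and no stereocentre is formed.

Step 8
Reactants: 26 5-ethoxy-3-hydroxy-8-(2-methylbut-3-en-2-yl)-7-(triisopropylsilyloxy)-2-[4-(triisopropylsilyloxy)phenyl]-4H-chromen-4-one
Product: 28 3,5,7-trihydroxy-2-(4-hydroxyphenyl)-8-(2-methylbut-3-en-2-yl)-4H-chromen-4-one (target), via 5-hydroxy bis-silyl ether 27 (not isolated)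
Conditions: BCl3 (3 equiv), n-Bu4NI (3 equiv), 2,6-di-tert-butyl-4-methylpyridine (1.5 equiv), CH2Cl2, −78 → 0 °C; cold aq. NaHCO3; then n-Bu4NF (2.5 equiv), AcOH (2.5 equiv), THF, 0 °C, Ar
Reagents that add atoms: none
Why: Chelation-assisted cleavage of the ether peri to the carbonyl (boron binds O4 and O5, iodide dealkylates the ethyl oxonium, the hindered pyridine takes up the HCl from borylation of the 3-hydroxyl), run while O7 is still silylated so that the alkene has no free ortho-phenol to cyclise onto, followed by fluoride desilylation under acetic acid buffering that keeps the polyphenol protonated; no stereocentre is formed.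

Compound list
1 | methyl 2,2-dimethylbut-3-enoate | C=CC(C)(C)C(=O)OC | starting material
2 | dibromomethane | BrCBr | starting material
3 | triisopropylsilyl chloride | CC(C)[Si](Cl)(C(C)C)C(C)C | starting material
4 | lithium 1,1-dibromo-3,3-dimethylpenta-1,4-dien-2-olate | [Li+].C=CC(C)(C)C([O-])=C(Br)Br | intermediate (not isolated)
5 | lithium 3,3-dimethylpent-4-en-1-yn-1-olate | [Li+].C=CC(C)(C)C#C[O-] | intermediate (not isolated)
6 | triisopropyl[(3,3-dimethylpent-4-en-1-yn-1-yl)oxy]silane | C=CC(C)(C)C#CO[Si](C(C)C)(C(C)C)C(C)C | intermediate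
7 | 3-ethoxycyclobut-2-en-1-one | CCOC1=CC(=O)C1 | starting material
8 | 3-ethoxybuta-1,3-dien-1-one (vinylketene) | C=C(OCC)C=C=O | intermediate (not isolated)
9 | 4-(1-ethoxyvinyl)-2-(2-methylbut-3-en-2-yl)-3-(triisopropylsilyloxy)cyclobut-2-en-1-one, racemic | C=CC(C)(C)C1=C(O[Si](C(C)C)(C(C)C)C(C)C)C(C(=C)OCC)C1=O | intermediate (not isolated)
10 | 5-ethoxy-2-(2-methylbut-3-en-2-yl)-3-(triisopropylsilyloxy)hexa-1,3,5-trien-1-one, ketene arm and ethoxyvinyl arm cis on the 3,4-alkene | O=C=C(C(C)(C)C=C)/C(O[Si](C(C)C)(C(C)C)C(C)C)=C\C(=C)OCC | intermediate (not isolated)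
11 | 5-ethoxy-2-(2-methylbut-3-en-2-yl)-3-(triisopropylsilyloxy)cyclohexa-2,4-dien-1-one | O=C1CC(OCC)=CC(O[Si](C(C)C)(C(C)C)C(C)C)=C1C(C)(C)C=C | intermediate (not isolated)
12 | 5-ethoxy-2-(2-methylbut-3-en-2-yl)-3-(triisopropylsilyloxy)phenol | Oc1cc(OCC)cc(O[Si](C(C)C)(C(C)C)C(C)C)c1C(C)(C)C=C | intermediate
13 | paraformaldehyde (formaldehyde unit) | C=O | starting material
14 | 3-ethoxy-2-(hydroxymethyl)-6-(2-methylbut-3-en-2-yl)-5-(triisopropylsilyloxy)phenol (magnesium salt in the flask) | OCc1c(O)c(C(C)(C)C=C)c(O[Si](C(C)C)(C(C)C)C(C)C)cc1OCC | intermediate (not isolated)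
15 | 6-ethoxy-2-hydroxy-3-(2-methylbut-3-en-2-yl)-4-(triisopropylsilyloxy)benzaldehyde | O=Cc1c(O)c(C(C)(C)C=C)c(O[Si](C(C)C)(C(C)C)C(C)C)cc1OCC | intermediate
16 | 4-ethynylphenol | C#Cc1ccc(O)cc1 | starting material
17 | (4-ethynylphenoxy)triisopropylsilane | C#Cc1ccc(O[Si](C(C)C)(C(C)C)C(C)C)cc1 | intermediate
18 | lithium [4-(triisopropylsilyloxy)phenyl]acetylide | [Li+].[C-]#Cc1ccc(O[Si](C(C)C)(C(C)C)C(C)C)cc1 | intermediate (not isolated)
19 | 1-[6-ethoxy-2-hydroxy-3-(2-methylbut-3-en-2-yl)-4-(triisopropylsilyloxy)phenyl]-3-[4-(triisopropylsilyloxy)phenyl]prop-2-yn-1-ol, racemic | OC(C#Cc1ccc(O[Si](C(C)C)(C(C)C)C(C)C)cc1)c1c(O)c(C(C)(C)C=C)c(O[Si](C(C)C)(C(C)C)C(C)C)cc1OCC | intermediate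
20 | 1-[6-ethoxy-2-hydroxy-3-(2-methylbut-3-en-2-yl)-4-(triisopropylsilyloxy)phenyl]-3-[4-(triisopropylsilyloxy)phenyl]prop-2-yn-1-one | O=C(C#Cc1ccc(O[Si](C(C)C)(C(C)C)C(C)C)cc1)c1c(O)c(C(C)(C)C=C)c(O[Si](C(C)C)(C(C)C)C(C)C)cc1OCC | intermediate (not isolated)
21 | 3-(diethylamino)-1-[6-ethoxy-2-hydroxy-3-(2-methylbut-3-en-2-yl)-4-(triisopropylsilyloxy)phenyl]-3-[4-(triisopropylsilyloxy)phenyl]prop-2-en-1-one, alkene geometry not fixed | CCN(CC)C(=CC(=O)c1c(O)c(C(C)(C)C=C)c(O[Si](C(C)C)(C(C)C)C(C)C)cc1OCC)c1ccc(O[Si](C(C)C)(C(C)C)C(C)C)cc1 | intermediate (not isolated)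
22 | 5-ethoxy-8-(2-methylbut-3-en-2-yl)-7-(triisopropylsilyloxy)-2-[4-(triisopropylsilyloxy)phenyl]-4H-chromen-4-one | C=CC(C)(C)c1c(O[Si](C(C)C)(C(C)C)C(C)C)cc(OCC)c2c(=O)cc(-c3ccc(O[Si](C(C)C)(C(C)C)C(C)C)cc3)oc12 | intermediate
23 | hydrogen peroxide | OO | starting material
24 | 3-lithio derivative of 22 | C=CC(C)(C)c1c(O[Si](C(C)C)(C(C)C)C(C)C)cc(OCC)c2c(=O)c([Li])c(-c3ccc(O[Si](C(C)C)(C(C)C)C(C)C)cc3)oc12 | intermediate (not isolated)
25 | dimethyl boronate at C3 of 22 | C=CC(C)(C)c1c(O[Si](C(C)C)(C(C)C)C(C)C)cc(OCC)c2c(=O)c(B(OC)OC)c(-c3ccc(O[Si](C(C)C)(C(C)C)C(C)C)cc3)oc12 | intermediate (not isolated)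
26 | 5-ethoxy-3-hydroxy-8-(2-methylbut-3-en-2-yl)-7-(triisopropylsilyloxy)-2-[4-(triisopropylsilyloxy)phenyl]-4H-chromen-4-one | C=CC(C)(C)c1c(O[Si](C(C)C)(C(C)C)C(C)C)cc(OCC)c2c(=O)c(O)c(-c3ccc(O[Si](C(C)C)(C(C)C)C(C)C)cc3)oc12 | intermediate
27 | 3,5-dihydroxy-8-(2-methylbut-3-en-2-yl)-7-(triisopropylsilyloxy)-2-[4-(triisopropylsilyloxy)phenyl]-4H-chromen-4-one | C=CC(C)(C)c1c(O[Si](C(C)C)(C(C)C)C(C)C)cc(O)c2c(=O)c(O)c(-c3ccc(O[Si](C(C)C)(C(C)C)C(C)C)cc3)oc12 | intermediate (not isolated)
28 | 3,5,7-trihydroxy-2-(4-hydroxyphenyl)-8-(2-methylbut-3-en-2-yl)-4H-chromen-4-one, achiral | C=CC(C)(C)c1c(O)cc(O)c2c(=O)c(O)c(-c3ccc(O)cc3)oc12 | target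

Total step count: 8. Longest linear sequence: 7 (steps 1, 2, 3, 5, 6, 7, 8; step 4 is a one-step side branch).

Steps most likely to fail

Step 2. The electrocyclic opening of 7 may be slower than the thermal decay of the siloxyalkyne, or vinylketene 8 may oligomerise, or acylate the product phenol, faster than it is captured at the hindered alkyne carbon. The fallback sets out from 6 and returns at 12. Vinylketene 8 would be generated without the cyclobutenone, by Et3N-induced 1,4-dehydrochlorination of (E)-3-ethoxybut-2-enoyl chloride F1 (made beforehand from the corresponding acid with (COCl)2), added slowly at 0–23 °C to an excess of 6. The ketene–alkyne [2+2] to 9 would then run at low temperature, and brief heating to 80 °C would carry 9 through 10 and 11 to 12.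

Step 1. Acylation of LiCHBr2 by the α-quaternary ester may stay incomplete, or the 1,2-shift of the tertiary allylic group in the carbenoid may be sluggish, so that bromoketone-derived material is silylated instead of the ynolate. The fallback sets out from 1 and returns at 5. Ester 1 would be reduced with i-Bu2AlH at −78 °C to 2,2-dimethylbut-3-enal F2 and homologated with dimethyl (1-diazo-2-oxopropyl)phosphonate, K2CO3 and MeOH (Ohira–Bestmann) to 3,3-dimethylpent-4-en-1-yne F3. Deprotonation with LiN(SiMe3)2 would give lithium 3,3-dimethylpent-4-en-1-yn-1-ide F4, and oxidation of this acetylide with lithium tert-butyl peroxide would give ynolate 5, which is silylated as in step 1 to 6.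

Step 8. The vinyl group may be lost by hydrohalogenation or cationic rearrangement while boron halides and the 3-hydroxyl are together in the flask, or the ethyl ether may be cleaved incompletely. The fallback sets out from 22 and returns at 28. The ethyl ether would be cleaved with BCl3 and n-Bu4NI on flavone 22, which has no hydroxyl and so releases no acid in the flask, to give 5-hydroxy-8-(2-methylbut-3-en-2-yl)-7-(triisopropylsilyloxy)-2-[4-(triisopropylsilyloxy)phenyl]-4H-chromen-4-one F5. Silylation with i-Pr3SiOTf and 2,6-lutidine would give 8-(2-methylbut-3-en-2-yl)-5,7-bis(triisopropylsilyloxy)-2-[4-(triisopropylsilyloxy)phenyl]-4H-chromen-4-one F6. Lithiation as in step 7 would give the 3-lithio tris-silyl flavone F7, B(OMe)3 the 3-boronate tris-silyl flavone F8, and buffered H2O2 the 3-hydroxy-8-(2-methylbut-3-en-2-yl)-5,7-bis(triisopropylsilyloxy)-2-[4-(triisopropylsilyloxy)phenyl]-4H-chromen-4-one F9. From F9, n-Bu4NF with AcOH alone would release 28, so that no Lewis acid meets the flavonol.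

Further compounds
F1 | step 2 | (E)-3-ethoxybut-2-enoyl chloride | CCO/C(C)=C/C(Cl)=O
F2 | step 1 | 2,2-dimethylbut-3-enal | C=CC(C)(C)C=O
F3 | step 1 | 3,3-dimethylpent-4-en-1-yne | C=CC(C)(C)C#C
F4 | step 1 | lithium 3,3-dimethylpent-4-en-1-yn-1-ide | [Li+].[C-]#CC(C)(C)C=C
F5 | step 8 | 5-hydroxy-8-(2-methylbut-3-en-2-yl)-7-(triisopropylsilyloxy)-2-[4-(triisopropylsilyloxy)phenyl]-4H-chromen-4-one | C=CC(C)(C)c1c(O[Si](C(C)C)(C(C)C)C(C)C)cc(O)c2c(=O)cc(-c3ccc(O[Si](C(C)C)(C(C)C)C(C)C)cc3)oc12
F6 | step 8 | 8-(2-methylbut-3-en-2-yl)-5,7-bis(triisopropylsilyloxy)-2-[4-(triisopropylsilyloxy)phenyl]-4H-chromen-4-one | C=CC(C)(C)c1c(O[Si](C(C)C)(C(C)C)C(C)C)cc(O[Si](C(C)C)(C(C)C)C(C)C)c2c(=O)cc(-c3ccc(O[Si](C(C)C)(C(C)C)C(C)C)cc3)oc12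
F7 | step 8 | 3-lithio tris-silyl flavone | C=CC(C)(C)c1c(O[Si](C(C)C)(C(C)C)C(C)C)cc(O[Si](C(C)C)(C(C)C)C(C)C)c2c(=O)c([Li])c(-c3ccc(O[Si](C(C)C)(C(C)C)C(C)C)cc3)oc12
F8 | step 8 | 3-boronate tris-silyl flavone (dimethyl ester) | C=CC(C)(C)c1c(O[Si](C(C)C)(C(C)C)C(C)C)cc(O[Si](C(C)C)(C(C)C)C(C)C)c2c(=O)c(B(OC)OC)c(-c3ccc(O[Si](C(C)C)(C(C)C)C(C)C)cc3)oc12
F9 | step 8 | 3-hydroxy-8-(2-methylbut-3-en-2-yl)-5,7-bis(triisopropylsilyloxy)-2-[4-(triisopropylsilyloxy)phenyl]-4H-chromen-4-one | C=CC(C)(C)c1c(O[Si](C(C)C)(C(C)C)C(C)C)cc(O[Si](C(C)C)(C(C)C)C(C)C)c2c(=O)c(O)c(-c3ccc(O[Si](C(C)C)(C(C)C)C(C)C)cc3)oc12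
A1 | direct plan | kaempferol | O=c1c(O)c(-c2ccc(O)cc2)oc2cc(O)cc(O)c12
A2 | direct plan | kaempferol 3,5,7,4'-tetraacetate | CC(=O)Oc1ccc(cc1)-c1oc2cc(OC(C)=O)cc(OC(C)=O)c2c(=O)c1OC(C)=O
A3 | direct plan | kaempferol 7-O-prenyl ether 3,5,4'-triacetate | CC(=O)Oc1ccc(cc1)-c1oc2cc(OCC=C(C)C)cc(OC(C)=O)c2c(=O)c1OC(C)=O
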